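The nine-membered carbocycle is closed last, at C6–C7. This ring bond joins two unsubstituted methylenes and lies between C5 (fusion to the pyran) and C8 (the carbon of the exocyclic methylene, carried as a ketone ketal), so a sulfur atom can be placed between C6 and C7 and extruded. The precursor is a ten-membered cyclic sulfone that already contains the cyclobutane, the pyran, ring A and all five stereocentres, with C8 as a dioxolane. One Ramberg–Bäcklund reaction forms the C6–C7 bond with loss of SO2 and contracts the thiacycle to the carbocycle; the resulting alkene is then simply reduced.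

Key step: step 17

Remarks on the chemistry (assumptions):
- Locants follow caryophyllane numbering: cyclobutane C1(H)–C9(H)–C10H2–C11Me2; chain C2–C3; C4 (methyl, pyran O); C5 (pyran CH); C6, C7; C8 (future C=CH2); C1′ carries the isobutyl group; ring A is the tetramethylcyclohexenedione.
- The cyclobutane is built from an allenoate, not from an acrylate. In a polar [2+2] with the Me2C=CH terminus an acrylate would place its carbonyl-bearing carbon next to CMe2, whereas the target needs that carbon (C9) next to C1–H with CMe2 across the ring. An allenoate gives this pattern and also delivers C7 and C8.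
- Design of the sulfone: C8 is masked as a cyclic ketal, because a C7 carbanion is β to the ketal oxygens and a dioxolane cannot lose its alkoxide from the molecule. The ketal is installed before sulfur is oxidised, so no acidic β-keto sulfone is handled. C9 is equilibrated to trans before ring closure.
- The cyclobutane is too remote from C4=C5 to steer the cycloaddition of step 10. The two facial diastereomers are expected in similar amounts and are separated at that stage.

Step 1
Reactants: 1 but-3-ynoic acid; 2 2,2,2-trifluoroethanol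
Product: 4 2,2,2-trifluoroethyl buta-2,3-dienoate, via but-3-ynoate ester 3 (not isolated)
Conditions: DCC, DMAP (cat.), CH2Cl2, 0 °C → rt; then Et3N (cat.), rt
Reagents that add atoms: none
Why: Steglich esterification gives the but-3-ynoate, whose acidic propargylic CH2 lets the amine base shift it to the conjugated allenoate (propargyl–allenyl isomerisation).

Step 2
Reactants: 5 geraniol
Product: 6 geranyl benzoate
Conditions: BzCl, pyridine, DMAP (cat.), CH2Cl2, 0 °C → rt
Reagents that add atoms: benzoyl chloride, O=C(Cl)c1ccccc1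
Why: O-acylation of the primary allylic alcohol; the benzoate has no α-hydrogen, lowers the nucleophilicity of the C4=C5 alkene for step 3 and is removed by methoxide in step 9.

Step 3
Reactants: 6 geranyl benzoate; 4 2,2,2-trifluoroethyl buta-2,3-dienoate
Product: 7 cyclobutylidene acetate (2S)
Conditions: chiral oxazaborolidinium Lewis acid (20 mol %, enantiomer that delivers the 2S adduct), CH2Cl2, −78 → −40 °C
Reagents that add atoms: none
Why: Lewis-acid-catalysed enantioselective allenoate–alkene [2+2] cycloaddition, in which the more electron-rich remote Me2C=CH alkene attacks the central allene carbon through its CH terminus (C1–C9), the tertiary cation at C11 is captured by the γ-carbon (C10–C11) so that CMe2 ends up across the ring from C9, and the chiral Lewis acid selects the alkene face and sets C1.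

Step 4
Reactants: 7 cyclobutylidene acetate
Product: 8 cyclobutyl acetate (C9 epimers)
Conditions: Cu(OAc)2·H2O (5 mol %), 1,2-bis(diphenylphosphino)benzene, (MeO)2MeSiH, t-BuOH, toluene, rt
Reagents that add atoms: none
Why: Copper hydride 1,4-reduction touches only the conjugated ester; hydride should enter C9 mainly anti to the C1 chain, giving a cis-rich mixture at C9 that is corrected by equilibration in step 9.

Step 5
Reactants: 8 cyclobutyl acetate
Product: 9 α-hydroxy ester (epimers at C8 and C9)
Conditions: KHMDS, THF, −78 °C; 2-(phenylsulfonyl)-3-phenyloxaziridine; aq. NH4Cl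
Reagents that add atoms: 2-(phenylsulfonyl)-3-phenyloxaziridine, O=S(=O)(c1ccccc1)N1OC1c1ccccc1
Why: Davis hydroxylation of the potassium ester enolate puts oxygen on C8; the configuration at C8 is irrelevant because C8 becomes a ketone.

Step 6
Reactants: 9 α-hydroxy ester
Product: 10 1,2-diol benzoate
Conditions: NaBH4, EtOH, 0 °C
Reagents that add atoms: none
Why: Borohydride reduces the activated α-hydroxy trifluoroethyl ester to the primary C7 alcohol at 0 °C and leaves the benzoate and the alkene alone.

Step 7
Reactants: 10 1,2-diol benzoate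
Product: 11 C7 silyl ether
Conditions: TBDPSCl, imidazole, CH2Cl2, 0 °C
Reagents that add atoms: tert-butyl(chloro)diphenylsilane, CC(C)(C)[Si](Cl)(c1ccccc1)c1ccccc1
Why: Silylation with the bulky chlorosilane is selective for the primary C7 hydroxyl of the 1,2-diol.

Step 8
Reactants: 11 C7 silyl ether
Product: 12 α-silyloxy ketone (C9 epimers)
Conditions: Dess–Martin periodinane, NaHCO3, CH2Cl2, rt
Reagents that add atoms: none
Why: Buffered Dess–Martin oxidation of the secondary C8 alcohol gives the ketone without touching alkene, benzoate or silyl ether.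

Step 9
Reactants: 12 α-silyloxy ketone
Product: 13 trans keto alcohol (1R,9S)
Conditions: K2CO3, MeOH, rt
Reagents that add atoms: none
Why: Methoxide-mediated transesterification frees the allylic alcohol and at the same time equilibrates C9 through the ketone enolate to the thermodynamically preferred trans-1,2-disubstituted cyclobutane (C9 set under thermodynamic control; C1 carries no acidic hydrogen).

Step 10
Reactants: 13 trans keto alcohol; 14 syncarpic acid; 15 isovaleraldehyde
Product: 17 pyran alcohol (4R,5R,1′R), via quinone methide 16 (not isolated)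
Conditions: 14 (2 equiv), 15 (2 equiv), ethylenediammonium diacetate (10 mol %), 4 Å MS, toluene, 80 °C; separation of diastereomers by chromatography
Reagents that add atoms: none
Why: Domino Knoevenagel/inverse-electron-demand hetero-Diels–Alder reaction, in which 14 and 15 condense to the alkylidene trione 16 that adds across C4=C5 with O bonding to the more substituted C4 and C1′ to C5; suprafacial addition to the E alkene fixes C3 and C6 trans on the pyran, the orientation with CH2OH under ring A (hydrogen bond from the free hydroxyl to a ring A carbonyl) should place isobutyl cis to C6, and since the π-face is not differentiated by the remote cyclobutane the (4R,5R,1′R) adduct has to be separated from its facial diastereomer.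

Step 11
Reactants: 17 pyran alcohol
Product: 18 C6 thioacetate
Conditions: PPh3, DIAD, AcSH, THF, 0 °C → rt
Reagents that add atoms: thioacetic acid, CC(=O)S
Why: Mitsunobu reaction, an SN2 displacement of the activated primary C6 hydroxyl by thioacetate (pKa about 3.4), with no stereocentre involved.

Step 12
Reactants: 18 C6 thioacetate
Product: 19 α-hydroxy ketone
Conditions: HF·pyridine, THF, 0 °C → rt
Reagents that add atoms: none
Why: Fluoride cleaves the silyl ether under mildly acidic conditions that leave the thioester, the enol ether and the tertiary pyran ether untouched.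

Step 13
Reactants: 19 α-hydroxy ketone
Product: 20 keto mesylate
Conditions: MsCl, Et3N, CH2Cl2, −20 °C
Reagents that add atoms: methanesulfonyl chloride, CS(Cl)(=O)=O
Why: Sulfonylation of the primary α-hydroxy ketone gives an α-sulfonyloxy ketone, an SN2 electrophile of the α-halo ketone class, under conditions too mild to cleave the thioacetate.

Step 14
Reactants: 20 keto mesylate
Product: 22 ten-membered keto sulfide, via thiolate 21 (not isolated)
Conditions: K2CO3, degassed MeOH/THF (1:4), slow addition to 1 mM, 0 °C → rt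
Reagents that add atoms: none
Why: Methanolysis of the thioacetate releases the C6 thiolate, which displaces the α-keto mesylate at C7 intramolecularly (SN2, 10-exo-tet) under high dilution; the soft thiolate is far more nucleophilic toward this carbon than methoxide, and no stereocentre is formed.

Step 15
Reactants: 22 ten-membered keto sulfide
Product: 23 ketal sulfide
Conditions: (TMSOCH2)2, TMSOTf (10 mol %), CH2Cl2, −78 → −20 °C
Reagents that add atoms: 1,2-bis(trimethylsilyloxy)ethane, C[Si](C)(C)OCCO[Si](C)(C)C
Why: Noyori ketalisation converts the only unhindered, non-conjugated ketone (C8) into the dioxolane; the ring A ketone between two quaternary carbons and the vinylogous ester carbonyl should not react.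

Step 16
Reactants: 23 ketal sulfide
Product: 25 cyclic sulfone ketal, via sulfoxide 24 (not isolated)
Conditions: mCPBA (2.2 equiv), NaHCO3, CH2Cl2, 0 °C → rt
Reagents that add atoms: 3-chloroperoxybenzoic acid, OOC(=O)c1cccc(Cl)c1
Why: Peracid oxidation of the sulfide through the sulfoxide to the sulfone; the tetrasubstituted, acceptor-substituted enol ether alkene is not epoxidised and the ketal is stable to the buffered medium.

Step 17
Reactants: 25 cyclic sulfone ketal
Product: 28 (Z)-cyclononene ketal, via α-bromo sulfone 26 (not isolated), via episulfone 27 (not isolated)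
Conditions: KOH/Al2O3, CBr2F2, t-BuOH/CH2Cl2 (1:1), 0 °C → rt
Reagents that add atoms: none
Why: KOH on alumina removes a proton from a sulfone α-carbon (C7, further acidified by the ketal, or C6) and the carbanion takes Br+ from CBr2F2 to give 26; deprotonation at the other α-carbon then displaces bromide by 1,3-attack to the cis-fused episulfone 27, which loses SO2 in a cheletropic step and leaves the C6=C7 double bond, so that the ten-membered thiacycle becomes the nine-membered carbocycle. This is a Ramberg–Bäcklund ring contraction in the Meyers–Chan in situ halogenation variant, a known route from cyclic sulfones to medium-ring cycloalkenes. The only ring closed directly is the three-membered episulfone (3-exo-tet), and its collapse completes the nine-membered ring; no stereocentre is created, and the Z geometry is imposed by the ring and erased in step 18. The step needs deprotonation and halogenation to occur only next to sulfur: the dioxolane removes the C8 enolate and protects the C9 configuration, ring A carries no α-hydrogen, and C1′–H, the γ-position of a vinylogous ester, is far less acidic and shielded. A β-elimination from the C7 carbanion can at most open the dioxolane to a tethered alkoxide that adds back, and this bromine source releases only difluorocarbene, which, unlike dichlorocarbene, should not add to the new alkene.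

Step 18
Reactants: 28 (Z)-cyclononene ketal
Product: 29 saturated ketal
Conditions: 2-nitrobenzenesulfonyl hydrazide, Et3N, CH2Cl2, rt
Reagents that add atoms: none
Why: Diimide transfers H2 syn to the unpolarised cis-disubstituted alkene and should leave the tetrasubstituted enone alkene, the ketal and the ketones untouched.

Step 19
Reactants: 29 saturated ketal
Product: 30 C8 ketone
Conditions: 1 M aq. HCl, THF, rt
Reagents that add atoms: water, O
Why: Acid-catalysed hydrolysis of the dioxolane; the trans ring fusion at C9 is the thermodynamically preferred one for a cyclobutane-fused nine-membered ketone, so the now enolisable C9 should keep its configuration.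

Step 20
Reactants: 30 C8 ketone
Product: 31 Tomentodione B
Conditions: Ph3PCH3Br, KOt-Bu, toluene, rt → 50 °C
Reagents that add atoms: methyltriphenylphosphonium bromide, C[P+](c1ccccc1)(c1ccccc1)c1ccccc1.[Br-]
Why: Wittig methylenation of the C8 ketone, the classical last step of caryophyllane syntheses; the ring A ketone flanked by two quaternary carbons and the vinylogous ester are too hindered or too electron-rich to react, and C9 stays in its preferred trans configuration.

Compound list
1 | but-3-ynoic acid | C#CCC(=O)O | starting material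
2 | 2,2,2-trifluoroethanol | OCC(F)(F)F | starting material
3 | 2,2,2-trifluoroethyl but-3-ynoate (not isolated) | C#CCC(=O)OCC(F)(F)F | intermediate
4 | 2,2,2-trifluoroethyl buta-2,3-dienoate | C=C=CC(=O)OCC(F)(F)F | intermediate
5 | geraniol, (2E)-3,7-dimethylocta-2,6-dien-1-ol | CC(C)=CCC/C(C)=C/CO | starting material
6 | geranyl benzoate, (2E)-3,7-dimethylocta-2,6-dien-1-yl benzoate | CC(C)=CCC/C(C)=C/COC(=O)c1ccccc1 | intermediate
7 | 2,2,2-trifluoroethyl 2-[(2S)-2-[(3E)-5-(benzoyloxy)-3-methylpent-3-en-1-yl]-3,3-dimethylcyclobutylidene]acetate (geometry of the exocyclic C8=C9 bond not defined) | FC(F)(F)COC(=O)C=C1CC(C)(C)[C@@H]1CC/C(C)=C/COC(=O)c1ccccc1 | intermediate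
8 | 2,2,2-trifluoroethyl 2-[(2R)-2-[(3E)-5-(benzoyloxy)-3-methylpent-3-en-1-yl]-3,3-dimethylcyclobutyl]acetate (C9 epimers, cis-rich) | FC(F)(F)COC(=O)CC1CC(C)(C)[C@@H]1CC/C(C)=C/COC(=O)c1ccccc1 | intermediate
9 | 2,2,2-trifluoroethyl 2-[(2R)-2-[(3E)-5-(benzoyloxy)-3-methylpent-3-en-1-yl]-3,3-dimethylcyclobutyl]-2-hydroxyacetate (epimers at C8 and C9) | FC(F)(F)COC(=O)C(O)C1CC(C)(C)[C@@H]1CC/C(C)=C/COC(=O)c1ccccc1 | intermediate
10 | (2E)-5-[(1R)-4-(1,2-dihydroxyethyl)-2,2-dimethylcyclobutyl]-3-methylpent-2-en-1-yl benzoate (epimers at C8 and C9) | OCC(O)C1CC(C)(C)[C@@H]1CC/C(C)=C/COC(=O)c1ccccc1 | intermediate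
11 | (2E)-5-[(1R)-4-[2-(tert-butyldiphenylsilyloxy)-1-hydroxyethyl]-2,2-dimethylcyclobutyl]-3-methylpent-2-en-1-yl benzoate (epimers at C8 and C9) | CC(C)(C)[Si](OCC(O)C1CC(C)(C)[C@@H]1CC/C(C)=C/COC(=O)c1ccccc1)(c1ccccc1)c1ccccc1 | intermediate
12 | (2E)-5-[(1R)-4-[2-(tert-butyldiphenylsilyloxy)acetyl]-2,2-dimethylcyclobutyl]-3-methylpent-2-en-1-yl benzoate (C9 epimers) | CC(C)(C)[Si](OCC(=O)C1CC(C)(C)[C@@H]1CC/C(C)=C/COC(=O)c1ccccc1)(c1ccccc1)c1ccccc1 | intermediate
13 | 2-(tert-butyldiphenylsilyloxy)-1-[(1S,2R)-2-[(3E)-5-hydroxy-3-methylpent-3-en-1-yl]-3,3-dimethylcyclobutyl]ethan-1-one (trans cyclobutane; caryophyllane C1 R, C9 S) | CC(C)(C)[Si](OCC(=O)[C@H]1CC(C)(C)[C@@H]1CC/C(C)=C/CO)(c1ccccc1)c1ccccc1 | intermediate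
14 | syncarpic acid, 2,2,4,4-tetramethylcyclohexane-1,3,5-trione | CC1(C)C(=O)CC(=O)C(C)(C)C1=O | starting material
15 | isovaleraldehyde, 3-methylbutanal | CC(C)CC=O | starting material
16 | 2-(3-methylbutylidene)-4,4,6,6-tetramethylcyclohexane-1,3,5-trione (not isolated) | CC(C)CC=C1C(=O)C(C)(C)C(=O)C(C)(C)C1=O | intermediate
17 | (2R,3R,4R)-2-[2-[(1R,4S)-4-[2-(tert-butyldiphenylsilyloxy)acetyl]-2,2-dimethylcyclobutyl]ethyl]-3-(hydroxymethyl)-2,6,6,8,8-pentamethyl-4-(2-methylpropyl)-3,4-dihydro-2H-chromene-5,7(6H,8H)-dione (caryophyllane 1R,4R,5R,9S,1′R) | OC[C@H]2[C@@H](CC(C)C)C3=C(O[C@]2(C)CC[C@@H]2[C@@H](C(=O)CO[Si](c4ccccc4)(c4ccccc4)C(C)(C)C)CC2(C)C)C(C)(C)C(=O)C(C)(C)C3=O | intermediate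
18 | thioacetate: as 17 with the chromene C3 substituent CH2SC(O)CH3 in place of CH2OH (chromene 2R,3S,4R; caryophyllane 1R,4R,5S,9S,1′R) | CC(=O)SC[C@H]2[C@@H](CC(C)C)C3=C(O[C@]2(C)CC[C@@H]2[C@@H](C(=O)CO[Si](c4ccccc4)(c4ccccc4)C(C)(C)C)CC2(C)C)C(C)(C)C(=O)C(C)(C)C3=O | intermediate
19 | α-hydroxy ketone: as 18 with the cyclobutane substituent C(=O)CH2OH (1R,4R,5S,9S,1′R) | CC(=O)SC[C@H]2[C@@H](CC(C)C)C3=C(O[C@]2(C)CC[C@@H]2[C@@H](C(=O)CO)CC2(C)C)C(C)(C)C(=O)C(C)(C)C3=O | intermediate
20 | keto mesylate: as 19 with C(=O)CH2OSO2CH3 (1R,4R,5S,9S,1′R) | CC(=O)SC[C@H]2[C@@H](CC(C)C)C3=C(O[C@]2(C)CC[C@@H]2[C@@H](C(=O)COS(C)(=O)=O)CC2(C)C)C(C)(C)C(=O)C(C)(C)C3=O | intermediate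
21 | thiol (formed as thiolate, not isolated): as 20 with CH2SH at C5 | SC[C@H]2[C@@H](CC(C)C)C3=C(O[C@]2(C)CC[C@@H]2[C@@H](C(=O)COS(C)(=O)=O)CC2(C)C)C(C)(C)C(=O)C(C)(C)C3=O | intermediate
22 | ten-membered keto sulfide (1R,4R,5S,9S,1′R): ring C1–C2–C3–C4–C5–C6–S–C7–C8(=O)–C9, cyclobutane, pyran and ring A as in the target | O=C1CSC[C@H]3[C@@H](CC(C)C)C4=C(O[C@]3(C)CC[C@@H]3[C@@H]1CC3(C)C)C(C)(C)C(=O)C(C)(C)C4=O | intermediate
23 | ketal sulfide: C8 ethylene ketal (1,3-dioxolane) of 22 | O1CCOC12CSC[C@H]3[C@@H](CC(C)C)C4=C(O[C@]3(C)CC[C@@H]3[C@@H]2CC3(C)C)C(C)(C)C(=O)C(C)(C)C4=O | intermediate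
24 | sulfoxide of 23 (S-epimers, not isolated) | O1CCOC12CS(=O)C[C@H]3[C@@H](CC(C)C)C4=C(O[C@]3(C)CC[C@@H]3[C@@H]2CC3(C)C)C(C)(C)C(=O)C(C)(C)C4=O | intermediate
25 | ten-membered cyclic sulfone, sulfur between C6 and C7, C8 as dioxolane (1R,4R,5S,9S,1′R) | O1CCOC12CS(=O)(=O)C[C@H]3[C@@H](CC(C)C)C4=C(O[C@]3(C)CC[C@@H]3[C@@H]2CC3(C)C)C(C)(C)C(=O)C(C)(C)C4=O | intermediate
26 | 7-bromo derivative of 25 (C7 epimers, not isolated) | O1CCOC12C(Br)S(=O)(=O)C[C@H]3[C@@H](CC(C)C)C4=C(O[C@]3(C)CC[C@@H]3[C@@H]2CC3(C)C)C(C)(C)C(=O)C(C)(C)C4=O | intermediate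
27 | episulfone: cis-fused thiirane 1,1-dioxide across C6–C7 of the nine-membered ring (not isolated) | O1CCOC12C5C(S5(=O)=O)[C@H]3[C@@H](CC(C)C)C4=C(O[C@]3(C)CC[C@@H]3[C@@H]2CC3(C)C)C(C)(C)C(=O)C(C)(C)C4=O | intermediate
28 | (6Z)-C6=C7 cyclononene with C8 dioxolane (1R,4R,5S,9S,1′R) | O1CCOC12/C=C\[C@H]3[C@@H](CC(C)C)C4=C(O[C@]3(C)CC[C@@H]3[C@@H]2CC3(C)C)C(C)(C)C(=O)C(C)(C)C4=O | intermediate
29 | saturated ketal: 6,7-dihydro derivative of 28 | O1CCOC12CC[C@H]3[C@@H](CC(C)C)C4=C(O[C@]3(C)CC[C@@H]3[C@@H]2CC3(C)C)C(C)(C)C(=O)C(C)(C)C4=O | intermediate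
30 | C8 ketone: the target with C=O in place of C=CH2 at C8 (1R,4R,5S,9S,1′R) | O=C1CC[C@H]3[C@@H](CC(C)C)C4=C(O[C@]3(C)CC[C@@H]3[C@@H]1CC3(C)C)C(C)(C)C(=O)C(C)(C)C4=O | intermediate
31 | Tomentodione B (1R,4R,5S,9S,1′R) | C=C1CC[C@H]2[C@@H](CC(C)C)C3=C(O[C@]2(C)CC[C@@H]2[C@@H]1CC2(C)C)C(C)(C)C(=O)C(C)(C)C3=O | target

Total steps: 20. Longest linear sequence: 19 (geraniol, steps 2–20); step 1 is a side branch.

Steps most likely to fail

Step 17. The C7 carbanion, which is β to the ketal oxygens, may open the dioxolane faster than it is halogenated, or halogen transfer may outrun the 1,3-displacement and lead to over-halogenation. The fallback sets out from ketal sulfide 23 and installs the halogen before any carbanion is needed. NCS chlorination of the sulfide, expected at C6 (the α-carbon not deactivated by the ketal), gives the α-chloro sulfide F9. mCPBA then gives the α-chloro sulfone F10. KOt-Bu in THF at −78 → 0 °C triggers the classical two-stage Ramberg–Bäcklund reaction, in which the C7 carbanion can displace chloride at once. The sequence passes through episulfone 27 and rejoins the route at 28.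

Step 10. The remote cyclobutane gives no facial discrimination and the endo/exo preference is only moderate, so much material is lost on separation. The fallback sets out from 13 and closes the sulfur ring before the cycloaddition. A Mitsunobu reaction with thioacetic acid gives the allylic thioacetate F1, HF·pyridine the hydroxy ketone F2, and MsCl/Et3N the keto mesylate F3. K2CO3/MeOH under high dilution releases the thiol F4, whose thiolate closes the ten-membered (E)-cycloalkene keto sulfide F5. The cycloaddition with 14 and 15 is then run on F5, where the medium ring leaves only the outer face of the E alkene open and ties its orientation to the cyclobutane. The adduct is 22.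

Step 14. Attack of methoxide or enolisation at the α-mesyloxy ketone (Favorskii-type breakdown) and oligomerisation may compete with the slow ten-membered ring closure. The fallback sets out from 20 and closes the ring at the alcohol oxidation level. NaBH4/CeCl3 at −78 °C reduces the C8 ketone to the hydroxy mesylate F6. K2CO3/MeOH under high dilution gives the epoxy thiol F7 and, by opening of the terminal epoxide at C7, the ten-membered hydroxy sulfide F8. Dess–Martin oxidation returns to 22.

Further compounds
F1 | step 10 | allylic thioacetate: as 13 with CH2SC(O)CH3 in place of CH2OH | CC(C)(C)[Si](OCC(=O)[C@H]1CC(C)(C)[C@@H]1CC/C(C)=C/CSC(C)=O)(c1ccccc1)c1ccccc1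
F2 | step 10 | hydroxy ketone: S-[(2E)-5-[(1R,4S)-4-(hydroxyacetyl)-2,2-dimethylcyclobutyl]-3-methylpent-2-en-1-yl] ethanethioate | OCC(=O)[C@H]1CC(C)(C)[C@@H]1CC/C(C)=C/CSC(C)=O
F3 | step 10 | keto mesylate of F2 | CS(=O)(=O)OCC(=O)[C@H]1CC(C)(C)[C@@H]1CC/C(C)=C/CSC(C)=O
F4 | step 10 | thiol from F3 (formed as thiolate, not isolated) | CS(=O)(=O)OCC(=O)[C@H]1CC(C)(C)[C@@H]1CC/C(C)=C/CS
F5 | step 10 | ten-membered (E)-cycloalkene keto sulfide, ring C1–C2–C3–C4=C5–C6–S–C7–C8(=O)–C9, trans-fused cyclobutane (1R,9S) | O=C1CSC/C=C(C)/CC[C@@H]2[C@@H]1CC2(C)C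
F6 | step 14 | hydroxy mesylate: as 20 with CH(OH) at C8 (C8 epimers) | CC(=O)SC[C@H]2[C@@H](CC(C)C)C3=C(O[C@]2(C)CC[C@@H]2[C@@H](C(O)COS(C)(=O)=O)CC2(C)C)C(C)(C)C(=O)C(C)(C)C3=O
F7 | step 14 | epoxy thiol: C7–C8 oxirane, CH2SH at C5 (formed as thiolate, not isolated) | SC[C@H]2[C@@H](CC(C)C)C3=C(O[C@]2(C)CC[C@@H]2[C@@H](C4CO4)CC2(C)C)C(C)(C)C(=O)C(C)(C)C3=O
F8 | step 14 | ten-membered hydroxy sulfide: as 22 with CH(OH) at C8 | OC1CSC[C@H]3[C@@H](CC(C)C)C4=C(O[C@]3(C)CC[C@@H]3[C@@H]1CC3(C)C)C(C)(C)C(=O)C(C)(C)C4=O
F9 | step 17 | α-chloro sulfide: 6-chloro derivative of 23 (C6 epimers) | O1CCOC12CSC(Cl)[C@H]3[C@@H](CC(C)C)C4=C(O[C@]3(C)CC[C@@H]3[C@@H]2CC3(C)C)C(C)(C)C(=O)C(C)(C)C4=O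
F10 | step 17 | α-chloro sulfone: 6-chloro derivative of 25 (C6 epimers) | O1CCOC12CS(=O)(=O)C(Cl)[C@H]3[C@@H](CC(C)C)C4=C(O[C@]3(C)CC[C@@H]3[C@@H]2CC3(C)C)C(C)(C)C(=O)C(C)(C)C4=O
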